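**Plan**

- Numbering: ring A carries C1 (OMe), C2 (H), C3 (Me), C4 (depsidone C=O), C5 (diaryl ether O), C6 (CH2OH); ring B carries C1' (ether O), C2' (ester O), C3' (Me), C4' (OH), C5' (phthalide C=O), C6' (lactol carbon).
- Enabling feature: the ether oxygen on C5 and the acyl oxygen of the C4 carboxyl both end on the neighbouring ring B carbons C1' and C2', that is on one catechol, so C5 can be carried as the ketene acetal carbon of a 1,3-benzodioxole built on ring B.
- Retrosynthetic cuts, in order: lactol acetate and protecting groups; the lactone bond C4(=O)–O(C2') together with the ring A bonds C2–C3 and C4–C5 (one cascade from a diene and a but-2-ynoate); the C1=C2 bond (ester methylenation); the two ketene acetal C–O bonds (vinylic substitution on a gem-dibromoacrylate that supplies C1, C6, C5 and the CH2O carbon).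
- Forward order: ring B is elaborated from 2,4-dihydroxy-3-methylbenzoic acid into a protected catechol; the benzodioxole ring is closed on the dibromoacrylate; methylenation gives the diene; the key step builds ring A and expands the dioxole to the seven-membered lactone; acid deprotection closes the five-membered lactol ring.
- Stereochemistry: the single stereocentre (lactol carbon, R) is set by lipase-mediated dynamic kinetic acetylation of the racemic lactol and is uncovered last by lipase alcoholysis, which breaks no bond at that carbon.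

Key step: step 15

Assumption: the lactol carbon can epimerise through the ring-opened formyl acid, so the (R)-lactol is released last under neutral water-free conditions and is taken to hold its configuration on cold isolation; the lipase that acetylates the (R)-lactol has to be found by screening.

**Route**

Step 1
Reactants: 1 2,4-dihydroxy-3-methylbenzoic acid
Product: 3 2,4,5-trihydroxy-3-methylbenzoic acid, via aryl sulfate 2 (not isolated)
Conditions: K2S2O8, aq KOH, 5 °C → rt; then conc. HCl, 90 °C
Reagents that add atoms: potassium peroxodisulfate [K+].[K+].[O-]S(=O)(=O)OOS(=O)(=O)[O-]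
Why: Elbs persulfate oxidation; peroxodisulfate attacks the phenoxide at C5, the only free position para to a phenoxide oxygen, and acid hydrolyses the aryl sulfate.

Step 2
Reactants: 3 2,4,5-trihydroxy-3-methylbenzoic acid
Product: 4 tert-butyl 2,4,5-trihydroxy-3-methylbenzoate
Conditions: Me2NCH(Ot-Bu)2, PhMe, 80 °C
Reagents that add atoms: N,N-dimethylformamide di-tert-butyl acetal CN(C)C(OC(C)(C)C)OC(C)(C)C
Why: Esterification by an amide acetal; only the carboxylic acid is acidic enough to ionise the acetal and be tert-butylated, so the phenols stay free.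

Step 3
Reactants: 4 tert-butyl 2,4,5-trihydroxy-3-methylbenzoate
Product: 5 tert-butyl 4,5-bis(benzyloxy)-2-hydroxy-3-methylbenzoate
Conditions: BnBr (2.1 equiv), K2CO3, acetone, reflux, Ar
Reagents that add atoms: benzyl bromide BrCc1ccccc1
Why: Williamson etherification; the 2-hydroxyl is hydrogen-bonded to the ester carbonyl and flanked by the methyl group, so only the 4- and 5-hydroxyls should be alkylated.

Step 4
Reactants: 5 tert-butyl 4,5-bis(benzyloxy)-2-hydroxy-3-methylbenzoate
Product: 6 tert-butyl 4,5-bis(benzyloxy)-2-(methoxymethoxy)-3-methylbenzoate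
Conditions: NaH, MOMCl, DMF, 0 °C → rt
Reagents that add atoms: chloromethyl methyl ether COCCl
Why: Alkylation of the sodium phenoxide by the chloromethyl ether; irreversible deprotonation by NaH overcomes the hydrogen bond of the salicylate hydroxyl.

Step 5
Reactants: 6 tert-butyl 4,5-bis(benzyloxy)-2-(methoxymethoxy)-3-methylbenzoate
Product: 7 tert-butyl 3,4-bis(benzyloxy)-2-bromo-6-(methoxymethoxy)-5-methylbenzoate
Conditions: NBS, MeCN, 0 °C → rt, dark
Reagents that add atoms: N-bromosuccinimide O=C1CCC(=O)N1Br
Why: Electrophilic aromatic bromination at the only unsubstituted ring position (ortho to a benzyloxy group, para to the methyl group); NBS in acetonitrile favours ring over benzylic bromination.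

Step 6
Reactants: 7 tert-butyl 3,4-bis(benzyloxy)-2-bromo-6-(methoxymethoxy)-5-methylbenzoate
Product: 9 tert-butyl 3,4-bis(benzyloxy)-2-formyl-6-(methoxymethoxy)-5-methylbenzoate, via arylmagnesium chloride 8 (not isolated)
Conditions: i-PrMgCl·LiCl, THF, −15 °C; then DMF, −15 °C → rt; aq NH4Cl
Reagents that add atoms: N,N-dimethylformamide CN(C)C=O; isopropylmagnesium chloride CC(C)[Mg]Cl (magnesium in intermediate 8 only)
Why: Bromine–magnesium exchange is accelerated by the ortho ester and tolerates the hindered tert-butyl ester at low temperature; the arylmagnesium is then formylated by DMF (Bouveault aldehyde synthesis).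

Step 7
Reactants: 9 tert-butyl 3,4-bis(benzyloxy)-2-formyl-6-(methoxymethoxy)-5-methylbenzoate
Product: 10 tert-butyl 3,4-bis(benzyloxy)-2-(dimethoxymethyl)-6-(methoxymethoxy)-5-methylbenzoate
Conditions: HC(OMe)3, MeOH, PPTS (cat.), 40 °C
Reagents that add atoms: trimethyl orthoformate COC(OC)OC; methanol CO
Why: Acid-catalysed acetalisation driven by the orthoformate; the weak acid PPTS should spare the MOM ether and the tert-butyl ester, whose bulk also disfavours closure to a pseudo-ester.

Step 8
Reactants: 10 tert-butyl 3,4-bis(benzyloxy)-2-(dimethoxymethyl)-6-(methoxymethoxy)-5-methylbenzoate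
Product: 11 tert-butyl 2-(dimethoxymethyl)-3,4-dihydroxy-6-(methoxymethoxy)-5-methylbenzoate (ring B catechol; free hydroxyls on C1' and C2')
Conditions: H2 (1 atm), Pd/C, NaHCO3, EtOAc, rt
Reagents that add atoms: none
Why: Hydrogenolysis of aryl benzyl ethers over palladium; the bicarbonate buffer protects the dimethyl acetal and MOM ether from adventitious acid.

Step 9
Reactants: 12 methyl 2-(hydroxymethyl)acrylate
Product: 13 methyl 2-{[tert-butyl(diphenyl)silyl]oxymethyl}acrylate
Conditions: TBDPSCl, imidazole, CH2Cl2, 0 °C → rt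
Reagents that add atoms: tert-butyl(chloro)diphenylsilane CC(C)(C)[Si](Cl)(c1ccccc1)c1ccccc1
Why: Imidazole-promoted silylation of a primary alcohol; TBDPS is chosen because it should survive the later trifluoroacetic acid step.

Step 10
Reactants: 13 methyl 2-{[tert-butyl(diphenyl)silyl]oxymethyl}acrylate
Product: 15 methyl 3-{[tert-butyl(diphenyl)silyl]oxy}-2-oxopropanoate, via ozonide 14 (not isolated)
Conditions: O3, CH2Cl2, −78 °C; then Me2S, −78 °C → rt
Reagents that add atoms: ozone [O-][O+]=O
Why: Ozonolysis of the 1,1-disubstituted alkene and reductive work-up of the ozonide give the α-keto ester.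

Step 11
Reactants: 15 methyl 3-{[tert-butyl(diphenyl)silyl]oxy}-2-oxopropanoate
Product: 16 methyl 3,3-dibromo-2-{[tert-butyl(diphenyl)silyl]oxymethyl}acrylate
Conditions: CBr4, PPh3, Zn dust, CH2Cl2, 0 °C → rt
Reagents that add atoms: tetrabromomethane BrC(Br)(Br)Br
Why: Ramirez dibromomethylenation (first stage of the Corey–Fuchs sequence); the activated keto group of an α-keto ester reacts readily with the dibromomethylene ylide, and zinc consumes the Ph3PBr2 that could attack the silyl ether.

Step 12
Reactants: 11 ring B catechol; 16 methyl 3,3-dibromo-2-{[tert-butyl(diphenyl)silyl]oxymethyl}acrylate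
Product: 18 tert-butyl 4-(dimethoxymethyl)-2-[1-methoxy-1-oxo-3-{[tert-butyl(diphenyl)silyl]oxy}propan-2-ylidene]-6-(methoxymethoxy)-7-methyl-1,3-benzodioxole-5-carboxylate (either alkene geometry), via bromo aryloxy acrylate 17 (not isolated)
Conditions: Cs2CO3, DMF (degassed), 0 °C → 40 °C
Reagents that add atoms: none
Why: Two successive vinylic substitutions by addition–elimination at the β-carbon of the ester-activated gem-dibromoalkene, the second intramolecular and closing the five-membered dioxole, give the cyclic ketene acetal.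

Step 13
Reactants: 18 benzodioxol-2-ylidene ester
Product: 19 tert-butyl 4-(dimethoxymethyl)-2-[3-methoxy-1-{[tert-butyl(diphenyl)silyl]oxy}but-3-en-2-ylidene]-6-(methoxymethoxy)-7-methyl-1,3-benzodioxole-5-carboxylate (diene; either alkene geometry)
Conditions: Cp2TiMe2, PhMe/THF, 65 °C, dark; filtration through basic Al2O3; used at once
Reagents that add atoms: dimethyltitanocene [CH3-].[CH3-].[Ti+4].c1cc[cH-]c1.c1cc[cH-]c1
Why: Petasis methylenation converts the methyl ester into the methyl enol ether (its OMe becomes the C1 methoxy of ring A) under neutral conditions free of Lewis acid; the di-ortho-substituted tert-butyl ester of ring B should be too hindered to react.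

Step 14
Reactants: 20 but-2-ynoic acid; 21 pentafluorophenol
Product: 22 pentafluorophenyl but-2-ynoate
Conditions: DCC, CH2Cl2, 0 °C → rt
Reagents that add atoms: none
Why: Carbodiimide-mediated esterification; DMAP is left out because it would add to the ynoate.

Step 15
Reactants: 19 diene; 22 pentafluorophenyl but-2-ynoate
Product: 25 protected depsidone (ring A: C1 OMe, C3 Me, C6 CH2OTBDPS; ring B: C3' Me, C4' OMOM, C5' CO2t-Bu, C6' CH(OMe)2), via spiro cycloadduct 23 (not isolated), via phenol pentafluorophenyl ester 24 (not isolated)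
Conditions: PhMe, 100 °C (sealed); then DBU, PhMe (0.01 M), 0 °C → rt
Reagents that add atoms: none
Why: Proposed new method: the electron-rich terminal CH2 of diene 19 (C2) bonds to the methyl-bearing β-carbon of ynoate 22 and the ketene acetal carbon (C5) to its α-carbon in a polarised, possibly stepwise [4+2] addition that closes the six-membered ring A as spiro-1,4-cyclohexadiene 23. Loss of the C2 proton, which is doubly allylic and vinylogous to the ester, together with expulsion of one aryloxide from C5 aromatises ring A to 24, and the freed C2' phenoxide then closes the seven-membered lactone by 7-exo-trig acyl substitution on the neighbouring pentafluorophenyl ester, so that the five-membered dioxole is expanded to the dioxepinone. The closest known reaction type is the Diels–Alder addition and aromatisation of 1,1-dialkoxy-3-oxygenated butadienes (Brassard-type dienes) with alkynoates, which gives resorcylates with loss of one alkoxide; a catechol acetal whose leaving oxygen returns as the lactonising nucleophile has not been used in this way. No stereocentre is formed, since the spiro centre of 23 is destroyed on aromatisation. Two selectivities are needed: the regiochemistry of addition, secured by the matched polarity of the diene (nucleophilic at C2) and the ynoate (electrophilic at its β-carbon), and departure of the C2' rather than the C1' oxygen, secured because the C2' aryloxide is para to the C5' ester and so the better leaving group, while the more electron-rich C1' oxygen stays to stabilise the developing positive charge at C5. The pentafluorophenyl ester is chosen over a simple aryl ester because it makes the ynoate a better dienophile and makes acyl transfer to the ring B phenoxide downhill.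

Step 16
Reactants: 25 protected depsidone
Product: 27 racemic lactol (3-hydroxyphthalide on ring B; C4' OH free; C6 CH2OTBDPS retained), via formyl acid 26 (not isolated)
Conditions: TFA/CH2Cl2/H2O (10:30:1), 0 °C → rt
Reagents that add atoms: water O
Why: Acidolysis cleaves the tert-butyl ester by alkyl–oxygen fission and hydrolyses the acetal and MOM ether, the 2-formylbenzoic acid 26 closes to the hydroxyphthalide by ring–chain tautomerism, and the TBDPS ether should survive; the lactol forms as the racemate.

Step 17
Reactants: 27 racemic lactol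
Product: 28 (R)-lactol acetate (3-acetoxyphthalide; C6 CH2OTBDPS)
Conditions: immobilised Burkholderia cepacia lipase, vinyl acetate, Et3N (cat.), PhMe, 35 °C
Reagents that add atoms: vinyl acetate C=COC(C)=O
Why: Lipase-catalysed dynamic kinetic resolution by irreversible transesterification; the lactol enantiomers interconvert through ring-opened 26 (helped by Et3N) while the chiral active site of the enzyme acetylates only the (R)-lactol, which sets the sole stereocentre.

Step 18
Reactants: 28 (R)-lactol acetate
Product: 29 (R)-lactol acetate with free C6 hydroxymethyl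
Conditions: HF·pyridine, pyridine, THF, 0 °C → rt
Reagents that add atoms: none
Why: Fluoride-mediated desilylation under buffered conditions that are neither basic nor strongly acidic should leave the acylal, the depsidone ester and the stereocentre untouched.

Step 19
Reactants: 29 (R)-lactol acetate with free C6 hydroxymethyl
Product: 30 target compound, (R)-lactol
Conditions: immobilised Burkholderia cepacia lipase, n-BuOH, MTBE, 25 °C; filtration, cold crystallisation
Reagents that add atoms: none
Why: Lipase-catalysed alcoholysis breaks only the acyl–oxygen bond of the acetate under neutral anhydrous conditions, so the (R) configuration is retained, and the enzyme's preference for the (R)-acetate mirrors that of step 17.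

**Compound list**

1 | 2,4-dihydroxy-3-methylbenzoic acid | Cc1c(O)ccc(C(=O)O)c1O | starting material
2 | 2,4-dihydroxy-3-methyl-5-(sulfooxy)benzoic acid (potassium salt in the flask) | Cc1c(O)c(OS(=O)(=O)O)cc(C(=O)O)c1O | intermediate (not isolated)
3 | 2,4,5-trihydroxy-3-methylbenzoic acid | Cc1c(O)c(O)cc(C(=O)O)c1O | intermediate
4 | tert-butyl 2,4,5-trihydroxy-3-methylbenzoate | Cc1c(O)c(O)cc(C(=O)OC(C)(C)C)c1O | intermediate
5 | tert-butyl 4,5-bis(benzyloxy)-2-hydroxy-3-methylbenzoate | Cc1c(OCc2ccccc2)c(OCc2ccccc2)cc(C(=O)OC(C)(C)C)c1O | intermediate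
6 | tert-butyl 4,5-bis(benzyloxy)-2-(methoxymethoxy)-3-methylbenzoate | Cc1c(OCc2ccccc2)c(OCc2ccccc2)cc(C(=O)OC(C)(C)C)c1OCOC | intermediate
7 | tert-butyl 3,4-bis(benzyloxy)-2-bromo-6-(methoxymethoxy)-5-methylbenzoate | Cc1c(OCc2ccccc2)c(OCc2ccccc2)c(Br)c(C(=O)OC(C)(C)C)c1OCOC | intermediate
8 | arylmagnesium chloride from 7 (chloromagnesio group in place of bromine) | Cc1c(OCc2ccccc2)c(OCc2ccccc2)c([Mg]Cl)c(C(=O)OC(C)(C)C)c1OCOC | intermediate (not isolated)
9 | tert-butyl 3,4-bis(benzyloxy)-2-formyl-6-(methoxymethoxy)-5-methylbenzoate | Cc1c(OCc2ccccc2)c(OCc2ccccc2)c(C=O)c(C(=O)OC(C)(C)C)c1OCOC | intermediate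
10 | tert-butyl 3,4-bis(benzyloxy)-2-(dimethoxymethyl)-6-(methoxymethoxy)-5-methylbenzoate | Cc1c(OCc2ccccc2)c(OCc2ccccc2)c(C(OC)OC)c(C(=O)OC(C)(C)C)c1OCOC | intermediate
11 | tert-butyl 2-(dimethoxymethyl)-3,4-dihydroxy-6-(methoxymethoxy)-5-methylbenzoate (ring B catechol) | Cc1c(O)c(O)c(C(OC)OC)c(C(=O)OC(C)(C)C)c1OCOC | intermediate
12 | methyl 2-(hydroxymethyl)acrylate | C=C(CO)C(=O)OC | starting material
13 | methyl 2-{[tert-butyl(diphenyl)silyl]oxymethyl}acrylate | C=C(CO[Si](c1ccccc1)(c1ccccc1)C(C)(C)C)C(=O)OC | intermediate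
14 | methyl 3-{[tert-butyl(diphenyl)silyl]oxymethyl}-1,2,4-trioxolane-3-carboxylate (ozonide) | COC(=O)C1(CO[Si](c2ccccc2)(c2ccccc2)C(C)(C)C)OCOO1 | intermediate (not isolated)
15 | methyl 3-{[tert-butyl(diphenyl)silyl]oxy}-2-oxopropanoate | COC(=O)C(=O)CO[Si](c1ccccc1)(c1ccccc1)C(C)(C)C | intermediate
16 | methyl 3,3-dibromo-2-{[tert-butyl(diphenyl)silyl]oxymethyl}acrylate | COC(=O)C(CO[Si](c1ccccc1)(c1ccccc1)C(C)(C)C)=C(Br)Br | intermediate
17 | methyl 3-bromo-3-aryloxy-2-{[tert-butyl(diphenyl)silyl]oxymethyl}acrylate, aryl = ring B bound through the C2' oxygen, C1' hydroxyl free | COC(=O)C(CO[Si](c1ccccc1)(c1ccccc1)C(C)(C)C)=C(Br)Oc1c(O)c(C(OC)OC)c(C(=O)OC(C)(C)C)c(OCOC)c1C | intermediate (not isolated)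
18 | tert-butyl 4-(dimethoxymethyl)-2-[1-methoxy-1-oxo-3-{[tert-butyl(diphenyl)silyl]oxy}propan-2-ylidene]-6-(methoxymethoxy)-7-methyl-1,3-benzodioxole-5-carboxylate | COC(=O)C(CO[Si](c1ccccc1)(c1ccccc1)C(C)(C)C)=C1Oc2c(O1)c(C)c(OCOC)c(C(=O)OC(C)(C)C)c2C(OC)OC | intermediate
19 | tert-butyl 4-(dimethoxymethyl)-2-[3-methoxy-1-{[tert-butyl(diphenyl)silyl]oxy}but-3-en-2-ylidene]-6-(methoxymethoxy)-7-methyl-1,3-benzodioxole-5-carboxylate (diene) | C=C(OC)C(CO[Si](c1ccccc1)(c1ccccc1)C(C)(C)C)=C1Oc2c(O1)c(C)c(OCOC)c(C(=O)OC(C)(C)C)c2C(OC)OC | intermediate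
20 | but-2-ynoic acid | CC#CC(=O)O | starting material
21 | pentafluorophenol | Oc1c(F)c(F)c(F)c(F)c1F | starting material
22 | pentafluorophenyl but-2-ynoate | CC#CC(=O)Oc1c(F)c(F)c(F)c(F)c1F | intermediate
23 | spiro cycloadduct: ring A as a 1,4-cyclohexadiene (C2 H2, C3 Me, C4 CO2C6F5, C6 CH2OTBDPS, C1 OMe) spiro-fused at C5 to the ring B benzodioxole; racemic at the spiro carbon | COC1=C(CO[Si](c2ccccc2)(c3ccccc3)C(C)(C)C)C4(Oc5c(O4)c(C)c(OCOC)c(C(=O)OC(C)(C)C)c5C(OC)OC)C(C(=O)Oc6c(F)c(F)c(F)c(F)c6F)=C(C)C1 | intermediate (not isolated)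
24 | diaryl ether: aromatic ring A with C4 pentafluorophenyl ester and C5–O–C1' ether, free C2' hydroxyl on ring B | COc1cc(C)c(C(=O)Oc2c(F)c(F)c(F)c(F)c2F)c(Oc2c(O)c(C)c(OCOC)c(C(=O)OC(C)(C)C)c2C(OC)OC)c1CO[Si](c1ccccc1)(c1ccccc1)C(C)(C)C | intermediate (not isolated)
25 | protected depsidone (C6 CH2OTBDPS, C4' OMOM, C5' CO2t-Bu, C6' CH(OMe)2) | COc1cc(C)c2c(c1CO[Si](c3ccccc3)(c4ccccc4)C(C)(C)C)Oc5c(c(C)c(OCOC)c(C(=O)OC(C)(C)C)c5C(OC)OC)OC2=O | intermediate
26 | ring-opened formyl acid (C5' CO2H, C6' CHO, C4' OH, C6 CH2OTBDPS) | COc1cc(C)c2c(c1CO[Si](c3ccccc3)(c4ccccc4)C(C)(C)C)Oc5c(c(C)c(O)c(C(=O)O)c5C=O)OC2=O | intermediate (not isolated)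
27 | racemic lactol (3-hydroxyphthalide; C6 CH2OTBDPS) | COc1cc(C)c2c(c1CO[Si](c3ccccc3)(c4ccccc4)C(C)(C)C)Oc5c(c(C)c(O)c6c5C(O)OC6=O)OC2=O | intermediate
28 | (R)-lactol acetate (C6 CH2OTBDPS) | COc1cc(C)c2c(c1CO[Si](c3ccccc3)(c4ccccc4)C(C)(C)C)Oc5c(c(C)c(O)c6c5[C@H](OC(C)=O)OC6=O)OC2=O | intermediate
29 | (R)-lactol acetate with free C6 hydroxymethyl | COc1cc(C)c2c(c1CO)Oc1c(c(C)c(O)c3c1[C@H](OC(C)=O)OC3=O)OC2=O | intermediate
30 | target, (R) at the lactol carbon | COc1cc(C)c2c(c1CO)Oc1c(c(C)c(O)c3c1[C@H](O)OC3=O)OC2=O | target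

**Step count and risks**

Total: 19 steps. Longest linear sequence: 15 steps (steps 1–8, 12, 13, 15–19). Steps 9–11 and step 14 are side branches.

Steps most likely to fail:

1. Step 15. The cycloaddition of the β-methyl ynoate may be slower than thermal decay of the ketene acetal diene, or the C1' aryloxide may leave the spiro centre and lead to the regioisomeric depsidone. The fallback is a classical diaryl ether synthesis and lactonisation that sets out from catechol 11 and returns at 25.
 - Catechol 11 would be benzylated at the more acidic and less hindered C2' hydroxyl (BnBr, KHCO3, DMF) to give tert-butyl 4-(benzyloxy)-2-(dimethoxymethyl)-3-hydroxy-6-(methoxymethoxy)-5-methylbenzoate F1.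
 - Separately, commercial 1-fluoro-3-methoxy-5-methylbenzene (COc1cc(C)cc(F)c1) would be lithiated between fluorine and methoxy (n-BuLi, THF, −78 °C) and formylated with DMF to 2-fluoro-6-methoxy-4-methylbenzaldehyde F2.
 - Masking of the aldehyde in situ as its lithium amino alkoxide (lithium N,N,N'-trimethylethylenediamide), a second lithiation ortho to fluorine (s-BuLi) and a CO2 quench would give 2-fluoro-3-formyl-4-methoxy-6-methylbenzoic acid F3, which is benzylated (BnBr, K2CO3) to benzyl 2-fluoro-3-formyl-4-methoxy-6-methylbenzoate F4.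
 - Nucleophilic aromatic substitution of the fluoride of F4, activated by both ortho carbonyl groups, by the C1' phenoxide of F1 (K2CO3, DMF, 60 °C) would give the diaryl ether aldehyde F5.
 - NaBH4 reduction would give the diaryl ether alcohol F6, and TBDPSCl/imidazole the diaryl ether silyl ether F7.
 - Hydrogenolysis of both benzyl groups (H2, Pd/C, NaHCO3) would give the seco hydroxy acid F8, and DCC/DMAP lactonisation of its C2' hydroxyl onto the ring A acid returns to 25.

2. Step 13. The titanium methylidene may also methylenate the ring B tert-butyl ester, or the acid-labile ketene acetal may be lost while titanium residues are removed. The fallback sets out from dibromoacrylate 16 (with catechol 11) and returns at diene 19. Ester 16, which has no competing carbonyl group, would be methylenated first (Cp2TiMe2, PhMe, 65 °C) to 1,1-dibromo-3-methoxy-2-{[tert-butyl(diphenyl)silyl]oxymethyl}buta-1,3-diene F9. The cyclic ketene acetal would then be closed on catechol 11 by the known copper-catalysed double C–O coupling of 1,1-dibromoalkenes with phenols (copper iodide CuI, 2,2'-bipyridine, K3PO4, PhMe, 100 °C), which gives 19 directly.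

3. Step 17. The enzyme may not accept the bulky tetracyclic lactol, or may acetylate the (S)-lactol. The fallback is a classical resolution that sets out from 27 and returns at 28. Chemical acetylation of the lactol hydroxyl (Ac2O 1 equiv, pyridine, 0 °C; the hydrogen-bonded, hindered C4' phenol should react much more slowly) would give the racemic lactol acetate F10, which would be separated by preparative chromatography on a chiral stationary phase into 28 and the (S)-lactol acetate F11. F11 would be hydrolysed back to racemic 27 (aqueous TFA) and recycled.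

Further compounds

F1 | step 15 | tert-butyl 4-(benzyloxy)-2-(dimethoxymethyl)-3-hydroxy-6-(methoxymethoxy)-5-methylbenzoate | Cc1c(OCc2ccccc2)c(O)c(C(OC)OC)c(C(=O)OC(C)(C)C)c1OCOC
F2 | step 15 | 2-fluoro-6-methoxy-4-methylbenzaldehyde | COc1cc(C)cc(F)c1C=O
F3 | step 15 | 2-fluoro-3-formyl-4-methoxy-6-methylbenzoic acid | COc1cc(C)c(C(=O)O)c(F)c1C=O
F4 | step 15 | benzyl 2-fluoro-3-formyl-4-methoxy-6-methylbenzoate | COc1cc(C)c(C(=O)OCc2ccccc2)c(F)c1C=O
F5 | step 15 | diaryl ether aldehyde (ring A: C4 CO2Bn, C6 CHO; ring B bound through the C1' oxygen, C2' OBn) | COc1cc(C)c(C(=O)OCc2ccccc2)c(Oc2c(OCc3ccccc3)c(C)c(OCOC)c(C(=O)OC(C)(C)C)c2C(OC)OC)c1C=O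
F6 | step 15 | diaryl ether alcohol (C6 CH2OH) | COc1cc(C)c(C(=O)OCc2ccccc2)c(Oc2c(OCc3ccccc3)c(C)c(OCOC)c(C(=O)OC(C)(C)C)c2C(OC)OC)c1CO
F7 | step 15 | diaryl ether silyl ether (C6 CH2OTBDPS) | COc1cc(C)c(C(=O)OCc2ccccc2)c(Oc2c(OCc3ccccc3)c(C)c(OCOC)c(C(=O)OC(C)(C)C)c2C(OC)OC)c1CO[Si](c1ccccc1)(c1ccccc1)C(C)(C)C
F8 | step 15 | seco hydroxy acid (ring A C4 CO2H, ring B C2' OH) | COc1cc(C)c(C(=O)O)c(Oc2c(O)c(C)c(OCOC)c(C(=O)OC(C)(C)C)c2C(OC)OC)c1CO[Si](c1ccccc1)(c1ccccc1)C(C)(C)C
F9 | step 13 | 1,1-dibromo-3-methoxy-2-{[tert-butyl(diphenyl)silyl]oxymethyl}buta-1,3-diene | C=C(OC)C(CO[Si](c1ccccc1)(c1ccccc1)C(C)(C)C)=C(Br)Br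
F10 | step 17 | racemic lactol acetate (C6 CH2OTBDPS) | COc1cc(C)c2c(c1CO[Si](c3ccccc3)(c4ccccc4)C(C)(C)C)Oc5c(c(C)c(O)c6c5C(OC(C)=O)OC6=O)OC2=O
F11 | step 17 | (S)-lactol acetate (C6 CH2OTBDPS) | COc1cc(C)c2c(c1CO[Si](c3ccccc3)(c4ccccc4)C(C)(C)C)Oc5c(c(C)c(O)c6c5[C@@H](OC(C)=O)OC6=O)OC2=O
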